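**Plan**

- Numbering: tetrahydrofuran O1, C2 (bears ring C), C3 (bears CH2OH), C4 (bears the ring-B benzyl carbon), C5. Side chain: C7''(OH)–C8''(O–ring B)–C9''H2OH, carrying ring A.
- Retrosynthesis: cut C7''–C8'' (auxiliary aldol) and the ring-B O–C8'' bond (phenol alkylation), then O1–C2 (benzylic cation closure), then the C3–C2 bond and the C4–benzylic carbon bond together.
- Enabling feature: C4, C3 and C2 of the tetrahydrofuran with their three carbon substituents are the β-carbon, the α-carbon with its carbonyl (later CH2OH) and the aldol carbon of a butenolide; the acetal carbon of that butenolide becomes C5.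
- Forward: a dithiane, a menthyloxybutenolide and an aldehyde are joined in one step; desulfurisation and reduction give a triol; the only ring formed (the tetrahydrofuran) closes next; the glycerol ether is built last on ring B.
- Stereochemistry: C4 from the menthyl acetal (anti addition), C3 from C4 (anti aldol), C2 from the cationic closure trans to C3, C7''/C8'' from the syn boron aldol of an (S)-4-benzyloxazolidinone imide.

Key step: step 3

Assumption: the carbinol centre formed in the key step is carried as a mixture of both epimers and written without a descriptor until the cationic ring closure erases it; the menthyloxyfuranone is taken as a purchased reagent.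

**Step 1**
Reactants: 1 4-(benzyloxy)-3-methoxybenzaldehyde; 2 propane-1,3-dithiol
Product: 3 2-[4-(benzyloxy)-3-methoxyphenyl]-1,3-dithiane
Conditions: BF3·OEt2 (cat.), CH2Cl2, 0 °C to rt
Reagents that add atoms: none
Why: Lewis-acid-catalysed dithioacetalisation of an aryl aldehyde is routine, and the aryl benzyl ether is inert to catalytic BF3·OEt2 at this temperature.

**Step 2**
Reactants: 4 vanillin (4-hydroxy-3-methoxybenzaldehyde)
Product: 5 3-methoxy-4-(triisopropylsilyloxy)benzaldehyde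
Conditions: TIPSCl, imidazole, DMF, rt
Reagents that add atoms: triisopropylsilyl chloride, CC(C)[Si](Cl)(C(C)C)C(C)C
Why: Imidazole-promoted silyl ether formation is selective for the phenol and leaves the aldehyde untouched.

**Step 3**
Reactants: 3 2-[4-(benzyloxy)-3-methoxyphenyl]-1,3-dithiane; 6 (5R)-5-[(1R,2S,5R)-menthyloxy]furan-2(5H)-one; 5 3-methoxy-4-(triisopropylsilyloxy)benzaldehyde
Product: 9 (3S,4R,5R)-4-{2-[4-(benzyloxy)-3-methoxyphenyl]-1,3-dithian-2-yl}-3-{hydroxy[3-methoxy-4-(triisopropylsilyloxy)phenyl]methyl}-5-[(1R,2S,5R)-menthyloxy]dihydrofuran-2(3H)-one (both carbinol epimers), via 2-lithio-1,3-dithiane 7 (not isolated), via lithium enolate 8 (not isolated)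
Conditions: n-BuLi, THF, −78 to −20 °C; 6, −78 °C; 5, −78 °C; sat. NH4Cl, −78 °C
Reagents that add atoms: none
Why: n-BuLi turns 3 into the sulfur-stabilised benzylic carbanion 7, which adds in a conjugate (Michael) fashion to C4 of butenolide 6; the resulting lithium enolate 8 then adds through C3 to the aldehyde carbon of 5 (aldol), and the aldolate is protonated cold. The closest known reaction type is the tandem conjugate addition–aldol trapping of lithiated 2-aryl-1,3-dithianes on 5-alkoxy-2(5H)-furanones, used for lignan lactones. No ring closes; the step forms the ring-B benzylic carbon–C4 bond and the C3–carbinol carbon bond. C4 is set by the C5 acetal stereocentre, the carbanion entering on the face opposite the menthyloxy group (4R), and C3 is set by the new bulky dithianyl group at C4, the aldehyde entering anti to it (3S, trans,trans lactone); the carbinol centre is not controlled and need not be, since step 6 erases it. The step needs 1,4- over 1,2-regioselectivity, which the soft, hindered 2-aryl dithianyl anion secures, and two π-facial selections, which the acetal substituent and then the dithianyl substituent on the flat five-membered ring secure.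

**Step 4**
Reactants: 9 dithianyl lactone from step 3
Product: 10 (3S,4R,5R)-4-(4-hydroxy-3-methoxybenzyl)-3-{hydroxy[3-methoxy-4-(triisopropylsilyloxy)phenyl]methyl}-5-[(1R,2S,5R)-menthyloxy]dihydrofuran-2(3H)-one (both carbinol epimers)
Conditions: Raney Ni (W-2, excess, washed neutral), H2 (1 atm), EtOH, rt to reflux
Reagents that add atoms: none
Why: Raney Ni desulfurisation cleaves both C–S bonds of the dithiane and, under hydrogen, hydrogenolyses the aryl benzyl ether, while the aryl silyl ether, the lactone acetal, the benzylic hydroxyl and the ring stereocentres should survive the neutral medium.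

**Step 5**
Reactants: 10 phenol lactone from step 4
Product: 11 (2R,3R)-2-(4-hydroxy-3-methoxybenzyl)-3-{hydroxy[3-methoxy-4-(triisopropylsilyloxy)phenyl]methyl}butane-1,4-diol (both carbinol epimers)
Conditions: LiAlH4, THF, 0 °C to rt; then H2O, 15% NaOH, H2O
Reagents that add atoms: none
Why: Hydride reduction of the γ-alkoxy lactone opens the lactol, the hemiacetal expels menthoxide, and both aldehydes are reduced, so the carbonyl carbon and the acetal carbon each end as CH2OH without touching C3 or C4.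

**Step 6**
Reactants: 11 triol from step 5
Product: 12 [(2S,3R,4R)-4-(4-hydroxy-3-methoxybenzyl)-2-[3-methoxy-4-(triisopropylsilyloxy)phenyl]oxolan-3-yl]methanol
Conditions: (+)-10-camphorsulfonic acid (CSA, cat.), CH2Cl2, 0 °C to rt
Reagents that add atoms: none
Why: Acid ionises the p-silyloxybenzylic alcohol of either epimer to the same benzylic cation, which is captured by the hydroxymethyl oxygen on C4 in a 5-exo SN1 cycloetherification (the other hydroxymethyl could only give an oxetane), and closure places the ring-C aryl trans to the C3 substituent, giving the (2S) centre; mild acid and short contact avoid Friedel–Crafts closure onto ring B.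

**Step 7**
Reactants: 13 (S)-4-benzyloxazolidin-2-one; 14 bromoacetyl bromide
Product: 16 (S)-4-benzyl-3-(bromoacetyl)oxazolidin-2-one, via N-lithio oxazolidinone 15 (not isolated)
Conditions: n-BuLi, THF, −78 °C; 14, −78 to 0 °C
Reagents that add atoms: none
Why: N-acylation of the lithiated oxazolidinone is the standard entry to N-acyl oxazolidinones, and the acyl bromide reacts far faster than the alkyl bromide.

**Step 8**
Reactants: 12 tetrahydrofuran phenol from step 6; 16 (S)-4-benzyl-3-(bromoacetyl)oxazolidin-2-one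
Product: 17 (4S)-4-benzyl-3-{[4-({(3R,4R,5S)-4-(hydroxymethyl)-5-[3-methoxy-4-(triisopropylsilyloxy)phenyl]oxolan-3-yl}methyl)-2-methoxyphenoxy]acetyl}oxazolidin-2-one
Conditions: K2CO3, acetone, rt
Reagents that add atoms: none
Why: Williamson ether synthesis, in which the ring-B phenoxide displaces the activated α-bromide by SN2 while the aliphatic hydroxyl is not deprotonated and the aryl silyl ether is stable in aprotic acetone.

**Step 9**
Reactants: 17 aryloxyacetyl imide from step 8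
Product: 18 (4S)-4-benzyl-3-{[4-({(3R,4R,5S)-4-[(tert-butyldimethylsilyloxy)methyl]-5-[3-methoxy-4-(triisopropylsilyloxy)phenyl]oxolan-3-yl}methyl)-2-methoxyphenoxy]acetyl}oxazolidin-2-one
Conditions: TBSCl, imidazole, DMF, rt
Reagents that add atoms: tert-butyldimethylsilyl chloride, CC(C)(C)[Si](C)(C)Cl
Why: Standard silyl ether formation on the primary alcohol, needed because a free hydroxyl would consume the boron triflate of the next step.

**Step 10**
Reactants: 18 silylated imide from step 9; 5 3-methoxy-4-(triisopropylsilyloxy)benzaldehyde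
Product: 20 (4S)-4-benzyl-3-{(2S,3R)-2-[4-({(3R,4R,5S)-4-[(tert-butyldimethylsilyloxy)methyl]-5-[3-methoxy-4-(triisopropylsilyloxy)phenyl]oxolan-3-yl}methyl)-2-methoxyphenoxy]-3-hydroxy-3-[3-methoxy-4-(triisopropylsilyloxy)phenyl]propanoyl}oxazolidin-2-one, via boron enolate 19 (not isolated)
Conditions: Bu2BOTf, i-Pr2NEt, CH2Cl2, −78 to 0 °C; 5, −78 to 0 °C; pH 7 buffer, MeOH, H2O2, 0 °C
Reagents that add atoms: none
Why: Evans syn aldol, in which the (Z)-boron enolate 19 reacts through a Zimmerman–Traxler chair on the face opposite the auxiliary benzyl group, giving the (2S,3R) syn adduct, that is C8'' and C7'' in the threo (R,R) arrangement of the target.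

**Step 11**
Reactants: 20 aldol adduct from step 10
Product: 21 (1R,2R)-2-[4-({(3R,4R,5S)-4-[(tert-butyldimethylsilyloxy)methyl]-5-[3-methoxy-4-(triisopropylsilyloxy)phenyl]oxolan-3-yl}methyl)-2-methoxyphenoxy]-1-[3-methoxy-4-(triisopropylsilyloxy)phenyl]propane-1,3-diol
Conditions: LiBH4, THF, H2O (1 equiv), 0 °C; then 1 M NaOH
Reagents that add atoms: none
Why: Reductive cleavage of the N-acyl oxazolidinone with LiBH4 gives the primary alcohol C9'' and releases the auxiliary without epimerising C8''.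

**Step 12**
Reactants: 21 silylated diol from step 11
Product: 22 (1R,2R)-1-(4-hydroxy-3-methoxyphenyl)-2-[4-({(3R,4R,5S)-5-(4-hydroxy-3-methoxyphenyl)-4-(hydroxymethyl)oxolan-3-yl}methyl)-2-methoxyphenoxy]propane-1,3-diol (CNP0158473.2)
Conditions: TBAF, AcOH, THF, 0 °C to rt
Reagents that add atoms: none
Why: Fluoride-mediated desilylation removes the two aryl silyl ethers and the primary alkyl silyl ether, and buffering with AcOH keeps the liberated phenoxides from attacking the benzylic positions.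

**Compound list**

1 | 4-(benzyloxy)-3-methoxybenzaldehyde | COc1cc(C=O)ccc1OCc1ccccc1 | starting material
2 | propane-1,3-dithiol | SCCCS | starting material
3 | 2-[4-(benzyloxy)-3-methoxyphenyl]-1,3-dithiane | COc1cc(C2SCCCS2)ccc1OCc1ccccc1 | intermediate
4 | vanillin | COc1cc(C=O)ccc1O | starting material
5 | 3-methoxy-4-(triisopropylsilyloxy)benzaldehyde | COc1cc(C=O)ccc1O[Si](C(C)C)(C(C)C)C(C)C | intermediate
6 | (5R)-5-[(1R,2S,5R)-menthyloxy]furan-2(5H)-one | O=C1C=C[C@H](O[C@@H]2C[C@H](C)CC[C@H]2C(C)C)O1 | starting material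
7 | 2-lithio-2-[4-(benzyloxy)-3-methoxyphenyl]-1,3-dithiane (formed in the flask) | COc1cc(C2([Li])SCCCS2)ccc1OCc1ccccc1 | intermediate
8 | lithium enolate of (4R,5R)-4-{2-[4-(benzyloxy)-3-methoxyphenyl]-1,3-dithian-2-yl}-5-[(1R,2S,5R)-menthyloxy]dihydrofuran-2(3H)-one (formed in the flask) | COc1cc(C2(SCCCS2)[C@@H]3C=C(O[Li])O[C@H]3O[C@@H]4C[C@H](C)CC[C@H]4C(C)C)ccc1OCc1ccccc1 | intermediate
9 | (3S,4R,5R)-4-{2-[4-(benzyloxy)-3-methoxyphenyl]-1,3-dithian-2-yl}-3-{hydroxy[3-methoxy-4-(triisopropylsilyloxy)phenyl]methyl}-5-[(1R,2S,5R)-menthyloxy]dihydrofuran-2(3H)-one, both carbinol epimers | COc1cc(C2(SCCCS2)[C@H]3[C@H](O[C@@H]4C[C@H](C)CC[C@H]4C(C)C)OC(=O)[C@@H]3C(O)c5ccc(O[Si](C(C)C)(C(C)C)C(C)C)c(OC)c5)ccc1OCc1ccccc1 | intermediate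
10 | (3S,4R,5R)-4-(4-hydroxy-3-methoxybenzyl)-3-{hydroxy[3-methoxy-4-(triisopropylsilyloxy)phenyl]methyl}-5-[(1R,2S,5R)-menthyloxy]dihydrofuran-2(3H)-one, both carbinol epimers | COc1cc(C[C@H]3[C@H](O[C@@H]4C[C@H](C)CC[C@H]4C(C)C)OC(=O)[C@@H]3C(O)c5ccc(O[Si](C(C)C)(C(C)C)C(C)C)c(OC)c5)ccc1O | intermediate
11 | (2R,3R)-2-(4-hydroxy-3-methoxybenzyl)-3-{hydroxy[3-methoxy-4-(triisopropylsilyloxy)phenyl]methyl}butane-1,4-diol, both carbinol epimers | COc1cc(C[C@@H](CO)[C@H](CO)C(O)c2ccc(O[Si](C(C)C)(C(C)C)C(C)C)c(OC)c2)ccc1O | intermediate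
12 | [(2S,3R,4R)-4-(4-hydroxy-3-methoxybenzyl)-2-[3-methoxy-4-(triisopropylsilyloxy)phenyl]oxolan-3-yl]methanol | COc1cc(C[C@H]2CO[C@H](c3ccc(O[Si](C(C)C)(C(C)C)C(C)C)c(OC)c3)[C@H]2CO)ccc1O | intermediate
13 | (S)-4-benzyloxazolidin-2-one | O=C1N[C@@H](Cc2ccccc2)CO1 | starting material
14 | bromoacetyl bromide | BrCC(Br)=O | starting material
15 | N-lithio-(S)-4-benzyloxazolidin-2-one (formed in the flask) | [Li]N1[C@@H](Cc2ccccc2)COC1=O | intermediate
16 | (S)-4-benzyl-3-(bromoacetyl)oxazolidin-2-one | O=C(CBr)N1[C@@H](Cc2ccccc2)COC1=O | intermediate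
17 | (4S)-4-benzyl-3-{[4-({(3R,4R,5S)-4-(hydroxymethyl)-5-[3-methoxy-4-(triisopropylsilyloxy)phenyl]oxolan-3-yl}methyl)-2-methoxyphenoxy]acetyl}oxazolidin-2-one | COc1cc(C[C@H]2CO[C@H](c3ccc(O[Si](C(C)C)(C(C)C)C(C)C)c(OC)c3)[C@H]2CO)ccc1OCC(=O)N4[C@@H](Cc5ccccc5)COC4=O | intermediate
18 | (4S)-4-benzyl-3-{[4-({(3R,4R,5S)-4-[(tert-butyldimethylsilyloxy)methyl]-5-[3-methoxy-4-(triisopropylsilyloxy)phenyl]oxolan-3-yl}methyl)-2-methoxyphenoxy]acetyl}oxazolidin-2-one | COc1cc(C[C@H]2CO[C@H](c3ccc(O[Si](C(C)C)(C(C)C)C(C)C)c(OC)c3)[C@H]2CO[Si](C)(C)C(C)(C)C)ccc1OCC(=O)N4[C@@H](Cc5ccccc5)COC4=O | intermediate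
19 | (Z)-di-n-butylboron enolate of 18 (formed in the flask) | COc1cc(C[C@H]2CO[C@H](c3ccc(O[Si](C(C)C)(C(C)C)C(C)C)c(OC)c3)[C@H]2CO[Si](C)(C)C(C)(C)C)ccc1O/C=C(\OB(CCCC)CCCC)N4[C@@H](Cc5ccccc5)COC4=O | intermediate
20 | (4S)-4-benzyl-3-{(2S,3R)-2-[4-({(3R,4R,5S)-4-[(tert-butyldimethylsilyloxy)methyl]-5-[3-methoxy-4-(triisopropylsilyloxy)phenyl]oxolan-3-yl}methyl)-2-methoxyphenoxy]-3-hydroxy-3-[3-methoxy-4-(triisopropylsilyloxy)phenyl]propanoyl}oxazolidin-2-one | COc1cc(C[C@H]2CO[C@H](c3ccc(O[Si](C(C)C)(C(C)C)C(C)C)c(OC)c3)[C@H]2CO[Si](C)(C)C(C)(C)C)ccc1O[C@@H]([C@H](O)c6ccc(O[Si](C(C)C)(C(C)C)C(C)C)c(OC)c6)C(=O)N4[C@@H](Cc5ccccc5)COC4=O | intermediate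
21 | (1R,2R)-2-[4-({(3R,4R,5S)-4-[(tert-butyldimethylsilyloxy)methyl]-5-[3-methoxy-4-(triisopropylsilyloxy)phenyl]oxolan-3-yl}methyl)-2-methoxyphenoxy]-1-[3-methoxy-4-(triisopropylsilyloxy)phenyl]propane-1,3-diol | COc1cc(C[C@H]2CO[C@H](c3ccc(O[Si](C(C)C)(C(C)C)C(C)C)c(OC)c3)[C@H]2CO[Si](C)(C)C(C)(C)C)ccc1O[C@@H]([C@H](O)c6ccc(O[Si](C(C)C)(C(C)C)C(C)C)c(OC)c6)CO | intermediate
22 | (1R,2R)-1-(4-hydroxy-3-methoxyphenyl)-2-[4-({(3R,4R,5S)-5-(4-hydroxy-3-methoxyphenyl)-4-(hydroxymethyl)oxolan-3-yl}methyl)-2-methoxyphenoxy]propane-1,3-diol (CNP0158473.2) | COc1cc([C@@H](O)[C@@H](CO)Oc2ccc(C[C@H]3CO[C@H](c4ccc(O)c(OC)c4)[C@H]3CO)cc2OC)ccc1O | target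

**Step count**

Total: 12 steps. Longest linear sequence: 10 steps (1 → 3 → 9 → 10 → 11 → 12 → 17 → 18 → 20 → 21 → 22; steps 1, 3, 4, 5, 6, 8, 9, 10, 11, 12).

**Steps most likely to fail**

1. Step 3. The hindered lithium enolate 8 may be protonated, or the aldolate may revert before the quench, so that the aldehyde is not incorporated. Fallback: the two bond formations are separated. Setting out from 3 and 6, the conjugate addition alone is run and quenched with NH4Cl to give (4R,5R)-4-{2-[4-(benzyloxy)-3-methoxyphenyl]-1,3-dithian-2-yl}-5-[(1R,2S,5R)-menthyloxy]dihydrofuran-2(3H)-one F1. F1 is deprotonated with LiN(i-Pr)2 in THF at −78 °C, the enolate is transmetalated with ZnCl2, and 5 is added. The zinc aldolate is less prone to retro-aldol, the aldehyde should again enter anti to the dithianyl group, and the route is rejoined at 9.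

2. Step 4. Hydrogenolysis of the benzylic hydroxyl may accompany the slower cleavage of the aryl benzyl ether, or the benzyl ether may survive. Fallback: sulfur removal and debenzylation are given to two different reagents. From 9, Ni2B generated from NiCl2·6H2O and NaBH4 in MeOH–THF at 0 °C should remove only the sulfur and give (3S,4R,5R)-4-[4-(benzyloxy)-3-methoxybenzyl]-3-{hydroxy[3-methoxy-4-(triisopropylsilyloxy)phenyl]methyl}-5-[(1R,2S,5R)-menthyloxy]dihydrofuran-2(3H)-one F2. Hydrogenolysis of F2 over Pd/C under H2 in EtOAc, stopped after uptake of one equivalent, then gives 10.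

3. Step 10. Bu2BOTf may be sequestered by the ether oxygens of 18, leaving enolisation incomplete, or the electron-rich aldehyde may react sluggishly so that retro-aldol erodes diastereoselectivity. Fallback: the two side-chain stereocentres are set by a catalyst-controlled reduction instead of an auxiliary aldol.
   - Aldehyde 5 is homologated with ethyl diazoacetate and catalytic SnCl2 (Roskamp reaction) to ethyl 3-[3-methoxy-4-(triisopropylsilyloxy)phenyl]-3-oxopropanoate F3.
   - F3 is brominated with NBS to racemic ethyl 2-bromo-3-[3-methoxy-4-(triisopropylsilyloxy)phenyl]-3-oxopropanoate F4.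
   - Phenol 12 is alkylated with F4 (K2CO3, acetone) to ethyl 2-[4-({(3R,4R,5S)-4-(hydroxymethyl)-5-[3-methoxy-4-(triisopropylsilyloxy)phenyl]oxolan-3-yl}methyl)-2-methoxyphenoxy]-3-[3-methoxy-4-(triisopropylsilyloxy)phenyl]-3-oxopropanoate F5, whose C8'' epimers interconvert.
   - Asymmetric transfer hydrogenation with dynamic kinetic resolution (RuCl(p-cymene)[(S,S)-TsDPEN], HCO2H/Et3N) should give, as α-alkoxy β-keto esters do, the syn ester ethyl (2S,3R)-3-hydroxy-2-[4-({(3R,4R,5S)-4-(hydroxymethyl)-5-[3-methoxy-4-(triisopropylsilyloxy)phenyl]oxolan-3-yl}methyl)-2-methoxyphenoxy]-3-[3-methoxy-4-(triisopropylsilyloxy)phenyl]propanoate F6.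
   - LiBH4 reduces the ester to (1R,2R)-2-[4-({(3R,4R,5S)-4-(hydroxymethyl)-5-[3-methoxy-4-(triisopropylsilyloxy)phenyl]oxolan-3-yl}methyl)-2-methoxyphenoxy]-1-[3-methoxy-4-(triisopropylsilyloxy)phenyl]propane-1,3-diol F7.
   - TBAF/AcOH removes the two silyl groups of F7, and the route is rejoined at 22.

**Further compounds**

F1 | step 3 | (4R,5R)-4-{2-[4-(benzyloxy)-3-methoxyphenyl]-1,3-dithian-2-yl}-5-[(1R,2S,5R)-menthyloxy]dihydrofuran-2(3H)-one | COc1cc(C2(SCCCS2)[C@H]3[C@H](O[C@@H]4C[C@H](C)CC[C@H]4C(C)C)OC(=O)C3)ccc1OCc1ccccc1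
F2 | step 4 | (3S,4R,5R)-4-[4-(benzyloxy)-3-methoxybenzyl]-3-{hydroxy[3-methoxy-4-(triisopropylsilyloxy)phenyl]methyl}-5-[(1R,2S,5R)-menthyloxy]dihydrofuran-2(3H)-one, both carbinol epimers | COc1cc(C[C@H]3[C@H](O[C@@H]4C[C@H](C)CC[C@H]4C(C)C)OC(=O)[C@@H]3C(O)c5ccc(O[Si](C(C)C)(C(C)C)C(C)C)c(OC)c5)ccc1OCc1ccccc1
F3 | step 10 | ethyl 3-[3-methoxy-4-(triisopropylsilyloxy)phenyl]-3-oxopropanoate | CCOC(=O)CC(=O)c1ccc(O[Si](C(C)C)(C(C)C)C(C)C)c(OC)c1
F4 | step 10 | ethyl 2-bromo-3-[3-methoxy-4-(triisopropylsilyloxy)phenyl]-3-oxopropanoate, racemic | CCOC(=O)C(Br)C(=O)c1ccc(O[Si](C(C)C)(C(C)C)C(C)C)c(OC)c1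
F5 | step 10 | ethyl 2-[4-({(3R,4R,5S)-4-(hydroxymethyl)-5-[3-methoxy-4-(triisopropylsilyloxy)phenyl]oxolan-3-yl}methyl)-2-methoxyphenoxy]-3-[3-methoxy-4-(triisopropylsilyloxy)phenyl]-3-oxopropanoate, interconverting C2 epimers | CCOC(=O)C(Oc1ccc(C[C@H]2CO[C@H](c3ccc(O[Si](C(C)C)(C(C)C)C(C)C)c(OC)c3)[C@H]2CO)cc1OC)C(=O)c4ccc(O[Si](C(C)C)(C(C)C)C(C)C)c(OC)c4
F6 | step 10 | ethyl (2S,3R)-3-hydroxy-2-[4-({(3R,4R,5S)-4-(hydroxymethyl)-5-[3-methoxy-4-(triisopropylsilyloxy)phenyl]oxolan-3-yl}methyl)-2-methoxyphenoxy]-3-[3-methoxy-4-(triisopropylsilyloxy)phenyl]propanoate | CCOC(=O)[C@@H](Oc1ccc(C[C@H]2CO[C@H](c3ccc(O[Si](C(C)C)(C(C)C)C(C)C)c(OC)c3)[C@H]2CO)cc1OC)[C@H](O)c4ccc(O[Si](C(C)C)(C(C)C)C(C)C)c(OC)c4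
F7 | step 10 | (1R,2R)-2-[4-({(3R,4R,5S)-4-(hydroxymethyl)-5-[3-methoxy-4-(triisopropylsilyloxy)phenyl]oxolan-3-yl}methyl)-2-methoxyphenoxy]-1-[3-methoxy-4-(triisopropylsilyloxy)phenyl]propane-1,3-diol | OC[C@@H](Oc1ccc(C[C@H]2CO[C@H](c3ccc(O[Si](C(C)C)(C(C)C)C(C)C)c(OC)c3)[C@H]2CO)cc1OC)[C@H](O)c4ccc(O[Si](C(C)C)(C(C)C)C(C)C)c(OC)c4
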